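**Retrosynthetic overview**

- Ester disconnection at C3–O gives trienone alcohol 32 and (2E,4E,6S)-6-methylocta-2,4-dienoic acid 38 (from (S)-2-methylbutan-1-ol). The C7 isopropylidene comes from an acetone aldol–dehydration on the C8 dienone, and the C8 ketone from a C8 carbinol.
- Structural feature and key disconnection (eremophilane numbering): the diene C9=C10–C1=C2 spans ring B (C5–C10) and ring A (C1–C5, C10) through ring-fusion carbon C10, which is bonded to quaternary C5. Both ring alkenes are traced back to a C10≡C1 ethynyl group on C5, flanked by a C9 vinyl arm and a C2 isobutenyl arm.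
- Dienyne 22 comes from an α,α-disubstituted γ-butyrolactone 19 (carbonyl = C10, α-carbon = C5, β-carbon = C4, γ-carbon = C3) by lactol formation, Ohira–Bestmann alkynylation (which frees C3–OH) and silylation.
- C5 is set by two lactone-enolate alkylations anti to the C4 methyl (MeI, then iodide 17). C3 and C4 come from a phosphoric-acid-catalysed anti-crotylboration of 3-methylbut-2-enal, followed by hydroboration and oxidative lactonization.
- Ring order: temporary lactone (opened in step 11), then ring B and ring A in one operation (step 13).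

Key step: step 13

Remark: atoms carry eremophilane numbers throughout; iodide 17 is made and used as the racemate, so 19–24 are pairs of epimers at C8 (the 8R epimer is drawn and named), a centre that disappears when both epimers are oxidized to dienone 25.

**Route**

Step 1
Reactants: 1 3-methylbut-2-enal; 2 (E)-crotylboronic acid pinacol ester
Product: 4 (3R,4R)-3,6-dimethylhepta-1,5-dien-4-ol, via O-boryl adduct 3 (not isolated)
Conditions: (R)-TRIP phosphoric acid [(R)-3,3'-bis(2,4,6-triisopropylphenyl)-1,1'-binaphthyl-2,2'-diyl hydrogen phosphate] (5 mol %), toluene, −30 °C; aq. NaHCO3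
Reagents that add atoms: none
Why: Chiral-phosphoric-acid-catalysed crotylboration through a closed chair (Zimmerman–Traxler) transition state, in which the (E)-boronate gives the anti relationship of the future C3 carbinol and C4 methyl centres and the (R)-catalyst directs attack to the Re face of the aldehyde, setting both centres.

Step 2
Reactants: 4 (3R,4R)-3,6-dimethylhepta-1,5-dien-4-ol
Product: 6 (3R,4R)-3,6-dimethylhept-5-ene-1,4-diol, via bis-boryl adduct 5 (not isolated)
Conditions: 9-BBN-H (2.3 equiv), THF, 0 °C → rt; then NaOH, H2O2, 0 °C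
Reagents that add atoms: hydrogen peroxide, OO
Why: Brown hydroboration–oxidation, in which 9-BBN adds anti-Markovnikov to the monosubstituted alkene far faster than to the trisubstituted isobutenyl group and leaves both stereocentres untouched.

Step 3
Reactants: 6 (3R,4R)-3,6-dimethylhept-5-ene-1,4-diol
Product: 8 (4R,5R)-4-methyl-5-(2-methylprop-1-en-1-yl)oxolan-2-one, via lactol 7 (not isolated)
Conditions: TEMPO (10 mol %), PhI(OAc)2 (2.5 equiv), CH2Cl2, rt
Reagents that add atoms: none
Why: TEMPO/PhI(OAc)2 oxidative lactonization of a 1,4-diol, in which the primary alcohol is oxidized first, the aldehyde is trapped by the secondary hydroxyl as the lactol and the lactol is oxidized on to the trans-lactone.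

Step 4
Reactants: 8 (4R,5R)-4-methyl-5-(2-methylprop-1-en-1-yl)oxolan-2-one
Product: 10 (3R,4R,5R)-3,4-dimethyl-5-(2-methylprop-1-en-1-yl)oxolan-2-one, via lithium enolate 9 (not isolated)
Conditions: LiN(iPr)2 (1.05 equiv), THF, −78 °C; MeI, −78 → −40 °C
Reagents that add atoms: iodomethane, CI
Why: Lactone enolate alkylation, expected anti to the neighbouring C4 methyl, although the configuration at this carbon (future C5) is irrelevant here because it is planarized again in step 9.

Step 5
Reactants: 11 ethyl acetate; 12 acrolein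
Product: 14 ethyl 3-hydroxypent-4-enoate (racemic), via lithium enolate 13 (not isolated)
Conditions: LiN(iPr)2, THF, −78 °C; acrolein, −78 °C; aq. NH4Cl
Reagents that add atoms: none
Why: Aldol addition of an ester lithium enolate, which adds 1,2 to acrolein at low temperature; the carbinol centre (future C8) is deliberately left racemic.

Step 6
Reactants: 14 ethyl 3-hydroxypent-4-enoate
Product: 15 ethyl 3-[(triethylsilyl)oxy]pent-4-enoate (racemic)
Conditions: Et3SiCl, imidazole, CH2Cl2, 0 °C → rt
Reagents that add atoms: chlorotriethylsilane, CC[Si](Cl)(CC)CC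
Why: Imidazole-promoted silylation of a secondary alcohol, giving the ether that will later be cleaved selectively in the presence of a tert-butyldimethylsilyl ether.

Step 7
Reactants: 15 ethyl 3-[(triethylsilyl)oxy]pent-4-enoate
Product: 16 3-[(triethylsilyl)oxy]pent-4-en-1-ol (racemic)
Conditions: iBu2AlH (2.3 equiv), CH2Cl2, −78 → −20 °C; aq. potassium sodium tartrate
Reagents that add atoms: none
Why: Reduction of an ester to the primary alcohol with excess iBu2AlH, conditions under which the silyl ether and the vinyl group are inert.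

Step 8
Reactants: 16 3-[(triethylsilyl)oxy]pent-4-en-1-ol
Product: 17 triethyl[(5-iodopent-1-en-3-yl)oxy]silane (racemic)
Conditions: I2, PPh3, imidazole, CH2Cl2, 0 °C
Reagents that add atoms: iodine, II
Why: Appel-type (Garegg–Samuelsson) iodination of a primary alcohol by SN2 displacement of the oxyphosphonium group, buffered by imidazole so that the acid-labile silyl ether survives.

Step 9
Reactants: 10 (3R,4R,5R)-3,4-dimethyl-5-(2-methylprop-1-en-1-yl)oxolan-2-one; 17 triethyl[(5-iodopent-1-en-3-yl)oxy]silane
Product: 19 (3R,4R,5S)-3,4-dimethyl-5-(2-methylprop-1-en-1-yl)-3-{(3R)-3-[(triethylsilyl)oxy]pent-4-en-1-yl}oxolan-2-one, via lithium enolate 18 (not isolated)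
Conditions: LiN(iPr)2 (1.15 equiv), THF, −78 °C; 17 (1.3 equiv), DMPU, −78 → −10 °C
Reagents that add atoms: none
Why: Enolate alkylation that creates quaternary C5, the primary iodide attacking the tetrasubstituted lactone enolate on the face anti to the adjacent C4 methyl (the usual trans rule for β-substituted γ-butyrolactone enolates), so that the pentenyl arm ends trans and the C5 methyl cis to the C4 methyl as the target requires.

Step 10
Reactants: 19 quaternary lactone
Product: 20 (3R,4R,5S)-3,4-dimethyl-5-(2-methylprop-1-en-1-yl)-3-{(3R)-3-[(triethylsilyl)oxy]pent-4-en-1-yl}oxolan-2-ol (anomers)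
Conditions: iBu2AlH (1.2 equiv), CH2Cl2, −78 °C; aq. potassium sodium tartrate
Reagents that add atoms: none
Why: Partial reduction of a lactone with iBu2AlH at −78 °C, where the tetrahedral aluminium alkoxide persists and reduction stops at the lactol.

Step 11
Reactants: 20 lactol
Product: 21 (4S,5R,6R,9R)-6-ethynyl-2,5,6-trimethyl-9-[(triethylsilyl)oxy]undeca-2,10-dien-4-ol
Conditions: dimethyl (1-diazo-2-oxopropyl)phosphonate (2.5 equiv), K2CO3 (4 equiv), MeOH, 0 °C → rt (40 °C if slow)
Reagents that add atoms: dimethyl (1-diazo-2-oxopropyl)phosphonate, COP(=O)(OC)C(=[N+]=[N-])C(C)=O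
Why: Ohira–Bestmann (Seyferth–Gilbert) homologation, in which the open hydroxy-aldehyde form of the lactol is converted by the diazophosphonate anion into the terminal alkyne C10≡C1 (olefination, loss of N2, 1,2-hydrogen shift), releasing the C3 hydroxyl while quaternary C5 cannot epimerize.

Step 12
Reactants: 21 alkynol
Product: 22 tert-butyl({(4S,5R,6R,9R)-6-ethynyl-2,5,6-trimethyl-9-[(triethylsilyl)oxy]undeca-2,10-dien-4-yl}oxy)dimethylsilane (dienyne bis-silyl ether)
Conditions: TBSOTf, 2,6-lutidine, CH2Cl2, −78 → 0 °C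
Reagents that add atoms: tert-butyldimethylsilyl trifluoromethanesulfonate, CC(C)(C)[Si](C)(C)OS(=O)(=O)C(F)(F)F
Why: Silylation of a hindered secondary allylic alcohol with the silyl triflate, conditions that leave the terminal alkyne and the triethylsilyl ether unchanged.

Step 13
Reactants: 22 dienyne bis-silyl ether
Product: 23 (3S,4R,5R,8R)-3-[(tert-butyldimethylsilyl)oxy]-8-[(triethylsilyl)oxy]-11,12,13-trinoreremophila-1,9-diene
Conditions: second-generation Hoveyda–Grubbs catalyst RuCl2(H2IMes)(=CH-C6H4-2-OiPr) (10 mol %), toluene (0.005 M), 80 °C, argon sparge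
Reagents that add atoms: none
Why: The catalyst should load on the monosubstituted C9 vinyl group, and the C9 carbene adds to the C10≡C1 alkyne in the exo sense (C9–C10 bond, six-membered ring B, C9=C10), leaving a conjugated carbene on C1. That carbene then undergoes ring-closing metathesis with the C2=CMe2 alkene (C1=C2, six-membered ring A) and departs as a ruthenium isopropylidene, which passes 2-methylpropene to the next C9 vinyl group. The closest known reaction type is the tandem ring-closing metathesis of dienynes to fused bicyclic 1,3-dienes (ene–yne–ene cascade). No stereocentre is formed, and C3, C4, C5 and C8 are spectators. The selectivity needed is the order of events, start at C9 and not at C2 or at the alkyne; the substrate secures it through the monosubstituted versus trisubstituted alkene and the quaternary-flanked alkyne, while quaternary C5 gathers the three arms and high dilution disfavours intermolecular ene–yne coupling.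

Step 14
Reactants: 23 bicyclic diene
Product: 24 (3S,4R,5R,8R)-3-[(tert-butyldimethylsilyl)oxy]-11,12,13-trinoreremophila-1,9-dien-8-ol
Conditions: HF·pyridine, pyridine, THF, 0 °C
Reagents that add atoms: none
Why: Selective desilylation, the triethylsilyl ether being cleaved by buffered HF·pyridine much faster than the hindered tert-butyldimethylsilyl ether, in a medium too weakly acidic to ionize the doubly allylic C8 carbinol.

Step 15
Reactants: 24 dienol
Product: 25 (3S,4R,5R)-3-[(tert-butyldimethylsilyl)oxy]-11,12,13-trinoreremophila-1,9-dien-8-one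
Conditions: MnO2 (activated, excess), CH2Cl2, rt
Reagents that add atoms: none
Why: MnO2 oxidation of an allylic (dienylic) alcohol, in which both C8 epimers converge on one dienone and the C3 silyl ether is inert.

Step 16
Reactants: 25 dienone; 26 acetone
Product: 29 (3S,4R,5R,7S)-3-[(tert-butyldimethylsilyl)oxy]-11-hydroxyeremophila-1,9-dien-8-one, via lithium dienolate 27 (not isolated), via chlorozinc dienolate 28 (not isolated)
Conditions: LiN(iPr)2 (1.1 equiv), THF, −78 °C; ZnCl2, −78 °C; acetone, −78 °C; aq. NH4Cl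
Reagents that add atoms: none
Why: Directed aldol addition, LiN(iPr)2 deprotonating the dienone kinetically at the α′ carbon C7 and the zinc enolate adding to acetone without proton transfer or retro-aldol; the new C7 centre (addition expected anti to the angular C5 methyl) is removed in step 17.

Step 17
Reactants: 29 aldol adduct
Product: 31 (3S,4R,5R)-3-[(tert-butyldimethylsilyl)oxy]eremophila-1,7(11),9-trien-8-one, via mesylate 30 (not isolated)
Conditions: MsCl, Et3N, CH2Cl2, 0 °C; then DBU, rt
Reagents that add atoms: none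
Why: Mesylation of the tertiary alcohol (via sulfene) followed by E1cB elimination with DBU, which gives the conjugated tetrasubstituted C7=C11 isopropylidene enone as the favoured regioisomer under basic conditions.

Step 18
Reactants: 31 silyl ether trienone
Product: 32 (3S,4R,5R)-3-hydroxyeremophila-1,7(11),9-trien-8-one
Conditions: HF·pyridine, THF, 0 °C → rt
Reagents that add atoms: none
Why: Fluoride cleavage of the tert-butyldimethylsilyl ether under weakly acidic conditions, in which the cross-conjugated trienone does not enolize and the C3–O bond is not broken.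

Step 19
Reactants: 33 (S)-2-methylbutan-1-ol
Product: 34 (S)-2-methylbutanal
Conditions: 4-MeO-TEMPO (1 mol %), KBr, NaOCl, NaHCO3, CH2Cl2/H2O, 0 °C
Reagents that add atoms: none
Why: Anelli oxidation (oxoammonium salt with NaOCl as terminal oxidant), which stops at the aldehyde and under buffered two-phase conditions should not racemize the α-centre; the volatile aldehyde is used directly as a concentrated solution.

Step 20
Reactants: 34 (S)-2-methylbutanal; 35 triethyl 4-phosphonocrotonate
Product: 37 ethyl (2E,4E,6S)-6-methylocta-2,4-dienoate, via lithium phosphonate anion 36 (not isolated)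
Conditions: LiN(SiMe3)2, THF, −78 °C; then 34, −78 → 0 °C
Reagents that add atoms: none
Why: Vinylogous Horner–Wadsworth–Emmons olefination, the phosphonate anion reacting at the carbon α to phosphorus to give the new C4=C5 alkene with E geometry, while addition at −78 °C protects the α-stereocentre of the aldehyde.

Step 21
Reactants: 37 ethyl dienoate
Product: 38 (2E,4E,6S)-6-methylocta-2,4-dienoic acid
Conditions: LiOH, THF/MeOH/H2O, rt; then 1 M HCl
Reagents that add atoms: lithium hydroxide, [Li+].[OH-]
Why: Saponification by acyl–oxygen cleavage, which leaves the diene geometry and the remote C6 stereocentre unaffected.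

Step 22
Reactants: 32 trienone alcohol; 38 dienoic acid
Product: 40 (3S,4R,5R)-8-oxoeremophila-1,7(11),9-trien-3-yl (2E,4E,6S)-6-methylocta-2,4-dienoate (CNP0215744.1), via mixed anhydride 39 (not isolated)
Conditions: 2,4,6-Cl3C6H2COCl, Et3N, THF, rt; then 32, DMAP, toluene, rt
Reagents that add atoms: none
Why: Yamaguchi esterification, DMAP attacking the mixed anhydride at the dienoyl carbonyl and the acylpyridinium acylating the hindered C3 hydroxyl with retention at C3, since the C–O bond is not broken.

**Compound list**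

1 | 3-methylbut-2-enal | CC(C)=CC=O | starting material
2 | (E)-crotylboronic acid pinacol ester, 2-[(2E)-but-2-en-1-yl]-4,4,5,5-tetramethyl-1,3,2-dioxaborolane | C/C=C/CB1OC(C)(C)C(C)(C)O1 | starting material
3 | O-pinacolboryl ether of 4 | C=C[C@@H](C)[C@@H](OB1OC(C)(C)C(C)(C)O1)C=C(C)C | intermediate (not isolated)
4 | (3R,4R)-3,6-dimethylhepta-1,5-dien-4-ol | C=C[C@@H](C)[C@@H](O)C=C(C)C | intermediate
5 | bis(9-borabicyclo[3.3.1]nonyl) adduct of 4 (C-boryl at C1, O-boryl at C4) | B1(C2CCCC1CCC2)CC[C@@H](C)[C@@H](OB1C2CCCC1CCC2)C=C(C)C | intermediate (not isolated)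
6 | (3R,4R)-3,6-dimethylhept-5-ene-1,4-diol | OCC[C@@H](C)[C@@H](O)C=C(C)C | intermediate
7 | (4R,5R)-4-methyl-5-(2-methylprop-1-en-1-yl)oxolan-2-ol (anomers) | OC1C[C@@H](C)[C@@H](O1)C=C(C)C | intermediate (not isolated)
8 | (4R,5R)-4-methyl-5-(2-methylprop-1-en-1-yl)oxolan-2-one | O=C1C[C@@H](C)[C@@H](O1)C=C(C)C | intermediate
9 | lithium enolate of 8 | [Li+].[O-]C1=C[C@@H](C)[C@@H](O1)C=C(C)C | intermediate (not isolated)
10 | (3R,4R,5R)-3,4-dimethyl-5-(2-methylprop-1-en-1-yl)oxolan-2-one | O=C1[C@H](C)[C@@H](C)[C@@H](O1)C=C(C)C | intermediate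
11 | ethyl acetate | CCOC(C)=O | starting material
12 | acrolein (prop-2-enal) | C=CC=O | starting material
13 | lithium enolate of ethyl acetate | [Li+].[O-]C(=C)OCC | intermediate (not isolated)
14 | ethyl 3-hydroxypent-4-enoate (racemic) | CCOC(=O)CC(O)C=C | intermediate
15 | ethyl 3-[(triethylsilyl)oxy]pent-4-enoate (racemic) | CCOC(=O)CC(O[Si](CC)(CC)CC)C=C | intermediate
16 | 3-[(triethylsilyl)oxy]pent-4-en-1-ol (racemic) | OCCC(O[Si](CC)(CC)CC)C=C | intermediate
17 | triethyl[(5-iodopent-1-en-3-yl)oxy]silane (racemic) | ICCC(O[Si](CC)(CC)CC)C=C | intermediate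
18 | lithium enolate of 10 | [Li+].[O-]C1=C(C)[C@@H](C)[C@@H](O1)C=C(C)C | intermediate (not isolated)
19 | (3R,4R,5S)-3,4-dimethyl-5-(2-methylprop-1-en-1-yl)-3-{(3R)-3-[(triethylsilyl)oxy]pent-4-en-1-yl}oxolan-2-one (8R epimer drawn) | O=C1[C@](C)(CC[C@@H](O[Si](CC)(CC)CC)C=C)[C@@H](C)[C@@H](O1)C=C(C)C | intermediate
20 | lactol of 19, (3R,4R,5S)-configured oxolan-2-ol (anomers) | OC1[C@](C)(CC[C@@H](O[Si](CC)(CC)CC)C=C)[C@@H](C)[C@@H](O1)C=C(C)C | intermediate
21 | (4S,5R,6R,9R)-6-ethynyl-2,5,6-trimethyl-9-[(triethylsilyl)oxy]undeca-2,10-dien-4-ol | C#C[C@](C)(CC[C@@H](O[Si](CC)(CC)CC)C=C)[C@@H](C)[C@@H](O)C=C(C)C | intermediate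
22 | tert-butyl({(4S,5R,6R,9R)-6-ethynyl-2,5,6-trimethyl-9-[(triethylsilyl)oxy]undeca-2,10-dien-4-yl}oxy)dimethylsilane (key-step precursor) | C#C[C@](C)(CC[C@@H](O[Si](CC)(CC)CC)C=C)[C@@H](C)[C@@H](O[Si](C)(C)C(C)(C)C)C=C(C)C | intermediate
23 | (3S,4R,5R,8R)-3-[(tert-butyldimethylsilyl)oxy]-8-[(triethylsilyl)oxy]-11,12,13-trinoreremophila-1,9-diene (key-step product) | CC(C)(C)[Si](C)(C)O[C@H]1C=CC2=C[C@H](O[Si](CC)(CC)CC)CC[C@]2(C)[C@H]1C | intermediate
24 | (3S,4R,5R,8R)-3-[(tert-butyldimethylsilyl)oxy]-11,12,13-trinoreremophila-1,9-dien-8-ol | CC(C)(C)[Si](C)(C)O[C@H]1C=CC2=C[C@H](O)CC[C@]2(C)[C@H]1C | intermediate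
25 | (3S,4R,5R)-3-[(tert-butyldimethylsilyl)oxy]-11,12,13-trinoreremophila-1,9-dien-8-one | CC(C)(C)[Si](C)(C)O[C@H]1C=CC2=CC(=O)CC[C@]2(C)[C@H]1C | intermediate
26 | acetone | CC(C)=O | starting material
27 | lithium C7–C8 dienolate of 25 | [Li+].CC(C)(C)[Si](C)(C)O[C@H]1C=CC2=CC([O-])=CC[C@]2(C)[C@H]1C | intermediate (not isolated)
28 | chlorozinc C7–C8 dienolate of 25 | CC(C)(C)[Si](C)(C)O[C@H]1C=CC2=CC(O[Zn]Cl)=CC[C@]2(C)[C@H]1C | intermediate (not isolated)
29 | (3S,4R,5R,7S)-3-[(tert-butyldimethylsilyl)oxy]-11-hydroxyeremophila-1,9-dien-8-one | CC(C)(C)[Si](C)(C)O[C@H]1C=CC2=CC(=O)[C@H](C(C)(C)O)C[C@]2(C)[C@H]1C | intermediate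
30 | 11-O-methanesulfonate of 29 | CC(C)(C)[Si](C)(C)O[C@H]1C=CC2=CC(=O)[C@H](C(C)(C)OS(C)(=O)=O)C[C@]2(C)[C@H]1C | intermediate (not isolated)
31 | (3S,4R,5R)-3-[(tert-butyldimethylsilyl)oxy]eremophila-1,7(11),9-trien-8-one | CC(C)(C)[Si](C)(C)O[C@H]1C=CC2=CC(=O)C(=C(C)C)C[C@]2(C)[C@H]1C | intermediate
32 | (3S,4R,5R)-3-hydroxyeremophila-1,7(11),9-trien-8-one | O[C@H]1C=CC2=CC(=O)C(=C(C)C)C[C@]2(C)[C@H]1C | intermediate
33 | (S)-2-methylbutan-1-ol | CC[C@H](C)CO | starting material
34 | (S)-2-methylbutanal | CC[C@H](C)C=O | intermediate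
35 | triethyl 4-phosphonocrotonate, ethyl (2E)-4-(diethoxyphosphoryl)but-2-enoate | CCOC(=O)/C=C/CP(=O)(OCC)OCC | starting material
36 | lithium salt of the C4 anion of 35 | [Li+].CCOC(=O)/C=C/[CH-]P(=O)(OCC)OCC | intermediate (not isolated)
37 | ethyl (2E,4E,6S)-6-methylocta-2,4-dienoate | CC[C@H](C)/C=C/C=C/C(=O)OCC | intermediate
38 | (2E,4E,6S)-6-methylocta-2,4-dienoic acid | CC[C@H](C)/C=C/C=C/C(=O)O | intermediate
39 | (2E,4E,6S)-6-methylocta-2,4-dienoic 2,4,6-trichlorobenzoic anhydride | CC[C@H](C)/C=C/C=C/C(=O)OC(=O)c1c(Cl)cc(Cl)cc1Cl | intermediate (not isolated)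
40 | (1R,2S,8aR)-1,8a-dimethyl-6-oxo-7-(propan-2-ylidene)-1,2,6,7,8,8a-hexahydronaphthalen-2-yl (2E,4E,6S)-6-methylocta-2,4-dienoate (CNP0215744.1) | CC[C@H](C)/C=C/C=C/C(=O)O[C@H]1C=CC2=CC(=O)C(=C(C)C)C[C@]2(C)[C@H]1C | target

**Step count**

Total: 22 steps. Longest linear sequence: 15 steps (steps 1–4, 9–18, 22). The iodide branch (steps 5–8) and the acid branch (steps 19–21) run in parallel.

**Steps most likely to fail**

1. Step 13 (key step). After the first closure the C1 carbene may fail to engage the hindered C2=CMe2 alkene, or the catalyst may be consumed by intermolecular alkyne–alkene coupling, so that turnover stops before ring A is closed. The fallback sets out from 22 and returns at 23, and runs the two closures as separate operations. With first-generation Grubbs catalyst RuCl2(PCy3)2(=CHPh) under ethylene (1 atm, CH2Cl2, rt) only the ring-closing ene–yne metathesis should occur, because this catalyst leaves the trisubstituted alkene alone and ethylene keeps the resting carbene as Ru=CH2. This should give the ring B vinylcyclohexene triene F1 (C9=C10 in the ring, C1=CH2 on C10). Ring-closing metathesis of F1 between C1=CH2 and C2=CMe2 with the second-generation Hoveyda–Grubbs catalyst (toluene, 80 °C) then closes ring A and delivers 23.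

2. Step 11. The α-quaternary lactol may stay closed, so that too little open aldehyde is present and the diazophosphonate is lost to methanolysis before homologation; long exposure to K2CO3/MeOH may also begin to cleave the triethylsilyl ether. The fallback sets out from 19 and returns at 22, by-passing 20 and 21, and makes an aldehyde that cannot cyclize. Excess iBu2AlH (CH2Cl2, −78 → 0 °C) reduces 19 to the C10/C3 diol F2. Pivaloyl chloride and pyridine (0 °C) acylate the primary hydroxyl to give the mono-pivalate F3. TBSOTf/2,6-lutidine silylates C3–OH to give the pivalate silyl ether F4. iBu2AlH (−78 °C) removes the pivalate to give the primary alcohol F5, and Dess–Martin periodinane gives the α-quaternary aldehyde F6. The Ohira–Bestmann reagent (K2CO3, MeOH) then converts F6 directly into 22.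

3. Step 9. Substitution at the unactivated iodide by the tetrasubstituted enolate may be slow, dehydroiodination of 17 may compete, and the facial preference may erode if the mixture has to be warmed. The fallback sets out from 10 and returns at 19, and builds the arm after a more reliable allylation. Enolate 18 is alkylated with allyl bromide (THF, −78 °C), again anti to the C4 methyl, to give the allyl lactone F7. 9-BBN-H followed by NaOH/H2O2 hydroborates only the terminal alkene and gives the primary alcohol F8. Dess–Martin periodinane gives the aldehyde F9. CH2=CHMgBr (THF, −78 °C) adds to the aldehyde in preference to the hindered lactone and gives the allylic alcohol F10 (both C8 epimers). Et3SiCl/imidazole then gives 19.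

**Further compounds**

F1 | step 13 | ring B vinylcyclohexene triene (C9=C10 closed, C1=CH2 on C10, 3-OTBS, 8-OTES) | C=CC1=C[C@H](O[Si](CC)(CC)CC)CC[C@]1(C)[C@@H](C)[C@@H](O[Si](C)(C)C(C)(C)C)C=C(C)C
F2 | step 11 | C10/C3 diol from full reduction of 19 | OC[C@](C)(CC[C@@H](O[Si](CC)(CC)CC)C=C)[C@@H](C)[C@@H](O)C=C(C)C
F3 | step 11 | C10 mono-pivalate of F2 | CC(C)(C)C(=O)OC[C@](C)(CC[C@@H](O[Si](CC)(CC)CC)C=C)[C@@H](C)[C@@H](O)C=C(C)C
F4 | step 11 | C10 pivalate, C3 tert-butyldimethylsilyl ether | CC(C)(C)C(=O)OC[C@](C)(CC[C@@H](O[Si](CC)(CC)CC)C=C)[C@@H](C)[C@@H](O[Si](C)(C)C(C)(C)C)C=C(C)C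
F5 | step 11 | C10 primary alcohol, C3 tert-butyldimethylsilyl ether | OC[C@](C)(CC[C@@H](O[Si](CC)(CC)CC)C=C)[C@@H](C)[C@@H](O[Si](C)(C)C(C)(C)C)C=C(C)C
F6 | step 11 | C10 aldehyde, C3 tert-butyldimethylsilyl ether | O=C[C@](C)(CC[C@@H](O[Si](CC)(CC)CC)C=C)[C@@H](C)[C@@H](O[Si](C)(C)C(C)(C)C)C=C(C)C
F7 | step 9 | (3R,4R,5S)-3,4-dimethyl-5-(2-methylprop-1-en-1-yl)-3-(prop-2-en-1-yl)oxolan-2-one | O=C1[C@](C)(CC=C)[C@@H](C)[C@@H](O1)C=C(C)C
F8 | step 9 | (3R,4R,5S)-3-(3-hydroxypropyl)-3,4-dimethyl-5-(2-methylprop-1-en-1-yl)oxolan-2-one | O=C1[C@](C)(CCCO)[C@@H](C)[C@@H](O1)C=C(C)C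
F9 | step 9 | 3-[(3R,4R,5S)-3,4-dimethyl-5-(2-methylprop-1-en-1-yl)-2-oxooxolan-3-yl]propanal | O=C1[C@](C)(CCC=O)[C@@H](C)[C@@H](O1)C=C(C)C
F10 | step 9 | (3R,4R,5S)-3-[(3R)-3-hydroxypent-4-en-1-yl]-3,4-dimethyl-5-(2-methylprop-1-en-1-yl)oxolan-2-one (8R epimer drawn) | O=C1[C@](C)(CC[C@@H](O)C=C)[C@@H](C)[C@@H](O1)C=C(C)C
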